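## Retrosynthetic overview

- Ring C is closed last: the O1–C2 bond by intramolecular Mitsunobu etherification of a C2 primary alcohol, which is uncovered by cleaving an E-propenyl group on C3.
- Structural handle: on ring B, C1' (bonded to C3) and C5' (bearing the 2-methylbut-3-en-2-yl group) each lie ortho to one of O2'/O4' and para to the other, so both ring B carbon substituents can be delivered from those oxygens by [3,3] shifts.
- Key disconnection: C1'–C3 (with the C3 stereocentre) and C5'–C(quaternary) back to a ring B bis-ether, O2' carrying an (R,E)-5-arylpent-3-en-2-yl group and O4' a prenyl group. Two aromatic Claisen rearrangements follow, one of which relays the carbinol chirality to C3.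
- The bis-ether comes from Mitsunobu inversion of an (S,E)-allylic alcohol with resorcinol mono-prenyl ether. The alcohol comes from (S)-but-3-yn-2-ol and a ring A benzyl bromide (copper-catalysed alkynylation, trans-reduction); the bromide comes from 2,4-dihydroxybenzaldehyde by an earlier prenyl ether Claisen shift.
- Ring order: rings A and B are bought as arenes; ring C is the only ring made.

Key step: step 11

Remark on the chemistry: (S)-but-3-yn-2-ol of high enantiomeric purity is assumed to be bought; the configuration of the target rests on it and on the chirality transfer in the key step.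

Shorthand: ArA = 4-(tert-butyldimethylsilyloxy)-2-(methoxymethoxy)-5-(2-methylbut-3-en-2-yl)phenyl; ArB = 2,4-bis(tert-butyldimethylsilyloxy)-5-(2-methylbut-3-en-2-yl)phenyl; TBS = tert-butyldimethylsilyl; MOM = methoxymethyl; BSA = N,O-bis(trimethylsilyl)acetamide; NMO = 4-methylmorpholine N-oxide; DIAD = diisopropyl azodicarboxylate; PhNEt2 = N,N-diethylaniline. Isoflavan numbering (O1, C2, C3, C4; ring A fused; ring B on C3 with primed locants) is used for atoms that end up in the target.

## Route

Step 1
Reactants: 1 2,4-dihydroxybenzaldehyde; 2 1-bromo-3-methylbut-2-ene (prenyl bromide)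
Product: 3 2-hydroxy-4-(3-methylbut-2-enyloxy)benzaldehyde
Conditions: K2CO3, acetone, rt
Reagents that add atoms: none
Why: Williamson etherification: the 2-hydroxyl is held in a hydrogen bond to the formyl group and is the weaker acid, so one equivalent of bromide should alkylate the free 4-hydroxyl only.

Step 2
Reactants: 3 2-hydroxy-4-(3-methylbut-2-enyloxy)benzaldehyde
Product: 4 2-(methoxymethoxy)-4-(3-methylbut-2-enyloxy)benzaldehyde
Conditions: MOMCl, i-Pr2NEt, CH2Cl2, 0 °C to reflux
Reagents that add atoms: chloromethyl methyl ether COCCl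
Why: Acetal protection of the chelated phenol by O-alkylation with the reactive chloromethyl ether under amine base; capping O2 also removes the hydrogen bond that would otherwise steer the coming allyl shift to C3.

Step 3
Reactants: 4 2-(methoxymethoxy)-4-(3-methylbut-2-enyloxy)benzaldehyde
Product: 6 4-hydroxy-2-(methoxymethoxy)-5-(2-methylbut-3-en-2-yl)benzaldehyde, via trimethylsilyl ether 5 (not isolated)
Conditions: BSA, PhNEt2, 190 °C (sealed tube); then citric acid, THF–H2O, rt
Reagents that add atoms: none
Why: Aromatic Claisen rearrangement of an aryl prenyl ether: the concerted [3,3] shift carries the dimethyl-substituted allyl terminus to C5, the open ortho position (C3 lies between two ether oxygens and no chelated phenol fixes the C3–C4 bond), while BSA silylates the new phenol at once so that abnormal Claisen and cyclisation pathways are shut off until the silyl group is washed off with mild acid.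

Step 4
Reactants: 6 4-hydroxy-2-(methoxymethoxy)-5-(2-methylbut-3-en-2-yl)benzaldehyde
Product: 7 4-(tert-butyldimethylsilyloxy)-2-(methoxymethoxy)-5-(2-methylbut-3-en-2-yl)benzaldehyde (ArA–CHO)
Conditions: TBSCl, imidazole, 4-(dimethylamino)pyridine (cat.), DMF, 40 °C
Reagents that add atoms: tert-butyldimethylsilyl chloride CC(C)(C)[Si](C)(C)Cl
Why: Standard silylation of a phenol; the silyl ether formed sits next to the quaternary carbon and should therefore be shielded from the bases and nucleophiles used later.

Step 5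
Reactants: 7 ArA–CHO
Product: 8 [4-(tert-butyldimethylsilyloxy)-2-(methoxymethoxy)-5-(2-methylbut-3-en-2-yl)phenyl]methanol (ArA–CH2OH)
Conditions: NaBH4, THF–EtOH, 0 °C
Reagents that add atoms: none
Why: Borohydride reduction of an aryl aldehyde to the benzylic alcohol, with no other reducible group present.

Step 6
Reactants: 8 ArA–CH2OH
Product: 9 1-(bromomethyl)-4-(tert-butyldimethylsilyloxy)-2-(methoxymethoxy)-5-(2-methylbut-3-en-2-yl)benzene (ArA–CH2Br)
Conditions: CBr4, PPh3, CH2Cl2, −20 to 0 °C
Reagents that add atoms: carbon tetrabromide BrC(Br)(Br)Br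
Why: Appel reaction: the alcohol is activated as an alkoxyphosphonium ion and displaced by bromide under neutral conditions that spare the acetal and the silyl ether; the electron-rich bromide should be used at once without storage.

Step 7
Reactants: 9 ArA–CH2Br; 10 (S)-but-3-yn-2-ol
Product: 11 (2S)-5-ArA-pent-3-yn-2-ol
Conditions: CuI (cat.), NaI (cat.), Cs2CO3, MeCN, rt
Reagents that add atoms: none
Why: Copper-catalysed benzylation of a terminal alkyne: the copper acetylide formed under carbonate base displaces the benzylic halide (iodide exchange speeds this), the free secondary hydroxyl is not deprotonated by carbonate, and the carbinol centre is not touched and stays S.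

Step 8
Reactants: 11 (2S)-5-ArA-pent-3-yn-2-ol
Product: 12 (2S,3E)-5-ArA-pent-3-en-2-ol
Conditions: NaAlH2(OCH2CH2OCH3)2, THF, 0 °C to rt; then H2O
Reagents that add atoms: none
Why: Hydroxyl-directed trans-hydroalumination of a propargylic alcohol: the alkoxyaluminate delivers hydride inside a five-membered ring and protonolysis of the alkenyl–aluminium bond gives the E-allylic alcohol only, with the S centre untouched.

Step 9
Reactants: 13 resorcinol; 2 1-bromo-3-methylbut-2-ene
Product: 14 3-(3-methylbut-2-enyloxy)phenol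
Conditions: K2CO3, acetone, reflux (13 in excess)
Reagents that add atoms: none
Why: Williamson mono-etherification, with resorcinol in excess to hold back the bis-ether, which is separated together with the recovered diol.

Step 10
Reactants: 12 (2S,3E)-5-ArA-pent-3-en-2-ol; 14 3-(3-methylbut-2-enyloxy)phenol
Product: 15 1-{[(2R,3E)-5-ArA-pent-3-en-2-yl]oxy}-3-(3-methylbut-2-enyloxy)benzene
Conditions: PPh3, DIAD, toluene, 0 °C
Reagents that add atoms: none
Why: Mitsunobu etherification: the phenoxide displaces the alkoxyphosphonium group in an SN2 step, so the carbinol carbon is inverted from S to R, and low temperature in a non-polar solvent should hold back SN2' attack and elimination.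

Step 11
Reactants: 15 1-{[(2R,3E)-5-ArA-pent-3-en-2-yl]oxy}-3-(3-methylbut-2-enyloxy)benzene
Product: 18 4-[(2S,3E)-1-ArA-pent-3-en-2-yl]-6-(2-methylbut-3-en-2-yl)benzene-1,3-diol, via mono-shifted trimethylsilyl ether 16 (not isolated), via bis(trimethylsilyl) ether 17 (not isolated)
Conditions: BSA, PhNEt2, 185 °C (sealed tube, Ar); then citric acid, THF–H2O, rt
Reagents that add atoms: none
Why: Both O-allyl groups of ring B should move by thermal, concerted, suprafacial [3,3]-sigmatropic shifts (aromatic Claisen rearrangements), each followed by re-aromatisation through a proton shift and capture of the new phenol by BSA: the secondary allyl group goes from O2' to C1' (forming C1'–C3) and the prenyl group goes from O4' to C5' with allylic inversion (forming the bond to the quaternary carbon). The closest known reaction types are the Claisen rearrangement of enantioenriched aryl ethers of secondary E-allylic alcohols with 1,3-chirality transfer and the rearrangement of aryl prenyl ethers to ortho-(2-methylbut-3-en-2-yl)phenols. No ring is closed. The one new stereocentre, C3, is controlled by the R carbinol carbon of the ether: in the chair transition state its methyl group sits equatorial, so the C–C bond forms on the alkene face from which the C–O bond departs, which gives the S centre of 18 (R at C3 once the propenyl group has become C2) and an E-propenyl group. The step needs migration to the outer ortho carbons C1' and C5' and not to C3', which is secured by the crowding of C3' between two oxygen substituents (one of them silylated after the first shift) against the size of the migrating termini (a secondary carbon bearing the ring A benzyl group and a carbon that becomes quaternary), helped by the para-directing effect of the meta oxygen donor. Chair-over-boat and concerted-over-ionic pathways are favoured by the E alkene, the basic non-polar amine solvent and the silyl trap, which also blocks the abnormal Claisen pathway that would otherwise scramble C3.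

Step 12
Reactants: 18 4-[(2S,3E)-1-ArA-pent-3-en-2-yl]-6-(2-methylbut-3-en-2-yl)benzene-1,3-diol
Product: 19 bis(tert-butyldimethylsilyl) ether of 18, (2S,3E)-1-ArA-2-ArB-pent-3-ene
Conditions: TBSCl, imidazole, 4-(dimethylamino)pyridine (cat.), DMF, 50 °C
Reagents that add atoms: tert-butyldimethylsilyl chloride CC(C)(C)[Si](C)(C)Cl
Why: Silylation of both ring B phenols under imidazole catalysis (warming for the hindered O4' next to the quaternary carbon), so that all three later-free phenols carry the same fluoride-labile group.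

Step 13
Reactants: 19 (2S,3E)-1-ArA-2-ArB-pent-3-ene
Product: 20 (4R)-5-ArA-4-ArB-pentane-2,3-diol (mixture of the two syn-diols, 2R,3R and 2S,3S)
Conditions: OsO4 (cat.), NMO, acetone–H2O, 0 °C
Reagents that add atoms: osmium tetroxide O=[Os](=O)(=O)=O; 4-methylmorpholine N-oxide C[N+]1([O-])CCOCC1; water O
Why: Catalytic dihydroxylation with OsO4 (Upjohn conditions): the electrophilic, bulky oxidant should add syn to the 1,2-disubstituted propenyl alkene much faster than to the two vinyl groups, each of which hangs on a quaternary carbon beside an ortho silyloxy group; the existing stereocentre is not involved and both syn-diols serve.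

Step 14
Reactants: 20 (4R)-5-ArA-4-ArB-pentane-2,3-diol
Product: 21 (2R)-3-ArA-2-ArB-propanal
Conditions: NaIO4, THF–pH 7 buffer, 0 °C
Reagents that add atoms: none
Why: Glycol cleavage through a cyclic periodate ester, run cold in neutral buffer and worked up quickly so that the enolisable alpha-aryl aldehyde keeps its configuration.

Step 15
Reactants: 21 (2R)-3-ArA-2-ArB-propanal
Product: 22 (2R)-3-ArA-2-ArB-propan-1-ol
Conditions: NaBH4, THF–EtOH, −20 °C
Reagents that add atoms: none
Why: Borohydride reduction of the aldehyde, which at low temperature is faster than enolisation, so the alpha stereocentre should be carried over unchanged (it is R in 21 and 22 by the change of substituent priorities only).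

Step 16
Reactants: 22 (2R)-3-ArA-2-ArB-propan-1-ol
Product: 23 (2R)-2-ArB-3-[4-(tert-butyldimethylsilyloxy)-2-hydroxy-5-(2-methylbut-3-en-2-yl)phenyl]propan-1-ol
Conditions: ZnBr2, n-PrSH, CH2Cl2, 0 °C
Reagents that add atoms: none
Why: Lewis acid–thiol cleavage of the aryl methoxymethyl acetal: ZnBr2 activates the acetal oxygen and the thiol captures the methoxymethyl cation within minutes, conditions to which aryl silyl ethers, the primary alcohol and the hindered vinyl groups should be inert.

Step 17
Reactants: 23 (2R)-2-ArB-3-[4-(tert-butyldimethylsilyloxy)-2-hydroxy-5-(2-methylbut-3-en-2-yl)phenyl]propan-1-ol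
Product: 24 (3R)-3-ArB-7-(tert-butyldimethylsilyloxy)-6-(2-methylbut-3-en-2-yl)-3,4-dihydro-2H-chromene
Conditions: PPh3, DIAD, THF, 0 °C to rt
Reagents that add atoms: none
Why: Intramolecular Mitsunobu etherification (6-exo-tet): the only free phenol, O1, displaces the activated primary C2 oxygen to close ring C, and since C3 is not a reacting centre its configuration is kept.

Step 18
Reactants: 24 (3R)-3-ArB-7-(tert-butyldimethylsilyloxy)-6-(2-methylbut-3-en-2-yl)-3,4-dihydro-2H-chromene
Product: 25 Manuifolin E, (3R)-3-[2,4-dihydroxy-5-(2-methylbut-3-en-2-yl)phenyl]-6-(2-methylbut-3-en-2-yl)-3,4-dihydro-2H-chromen-7-ol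
Conditions: Bu4NF, AcOH, THF, 0 °C to rt
Reagents that add atoms: none
Why: Fluoride cleavage of the three aryl silyl ethers, buffered with acetic acid so that the ortho-(2-methylbut-3-en-2-yl)phenols meet neither strong base nor the acid that would cyclise them to dihydrobenzofurans.

## Compound list

1 | 2,4-dihydroxybenzaldehyde | O=Cc1ccc(O)cc1O | starting material
2 | 1-bromo-3-methylbut-2-ene (prenyl bromide) | CC(C)=CCBr | starting material
3 | 2-hydroxy-4-(3-methylbut-2-enyloxy)benzaldehyde | O=Cc1ccc(OCC=C(C)C)cc1O | intermediate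
4 | 2-(methoxymethoxy)-4-(3-methylbut-2-enyloxy)benzaldehyde | O=Cc1ccc(OCC=C(C)C)cc1OCOC | intermediate
5 | 2-(methoxymethoxy)-5-(2-methylbut-3-en-2-yl)-4-(trimethylsilyloxy)benzaldehyde (formed in the flask) | O=Cc1cc(C(C)(C)C=C)c(O[Si](C)(C)C)cc1OCOC | intermediate
6 | 4-hydroxy-2-(methoxymethoxy)-5-(2-methylbut-3-en-2-yl)benzaldehyde | O=Cc1cc(C(C)(C)C=C)c(O)cc1OCOC | intermediate
7 | 4-(tert-butyldimethylsilyloxy)-2-(methoxymethoxy)-5-(2-methylbut-3-en-2-yl)benzaldehyde | O=Cc1cc(C(C)(C)C=C)c(O[Si](C)(C)C(C)(C)C)cc1OCOC | intermediate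
8 | [4-(tert-butyldimethylsilyloxy)-2-(methoxymethoxy)-5-(2-methylbut-3-en-2-yl)phenyl]methanol | OCc1cc(C(C)(C)C=C)c(O[Si](C)(C)C(C)(C)C)cc1OCOC | intermediate
9 | 1-(bromomethyl)-4-(tert-butyldimethylsilyloxy)-2-(methoxymethoxy)-5-(2-methylbut-3-en-2-yl)benzene | BrCc1cc(C(C)(C)C=C)c(O[Si](C)(C)C(C)(C)C)cc1OCOC | intermediate
10 | (S)-but-3-yn-2-ol | C[C@H](O)C#C | starting material
11 | (2S)-5-ArA-pent-3-yn-2-ol | C[C@H](O)C#CCc1cc(C(C)(C)C=C)c(O[Si](C)(C)C(C)(C)C)cc1OCOC | intermediate
12 | (2S,3E)-5-ArA-pent-3-en-2-ol | C[C@H](O)/C=C/Cc1cc(C(C)(C)C=C)c(O[Si](C)(C)C(C)(C)C)cc1OCOC | intermediate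
13 | resorcinol | Oc1cccc(O)c1 | starting material
14 | 3-(3-methylbut-2-enyloxy)phenol | CC(C)=CCOc1cccc(O)c1 | intermediate
15 | 1-{[(2R,3E)-5-ArA-pent-3-en-2-yl]oxy}-3-(3-methylbut-2-enyloxy)benzene | C[C@@H](Oc1cccc(OCC=C(C)C)c1)/C=C/Cc1cc(C(C)(C)C=C)c(O[Si](C)(C)C(C)(C)C)cc1OCOC | intermediate
16 | {2-[(2S,3E)-1-ArA-pent-3-en-2-yl]-5-(3-methylbut-2-enyloxy)phenoxy}trimethylsilane (formed in the flask; the secondary allyl group is expected to move first) | C/C=C/[C@@H](c1ccc(OCC=C(C)C)cc1O[Si](C)(C)C)Cc1cc(C(C)(C)C=C)c(O[Si](C)(C)C(C)(C)C)cc1OCOC | intermediate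
17 | bis(trimethylsilyl) ether of 18 (formed in the flask) | C/C=C/[C@@H](c1cc(C(C)(C)C=C)c(O[Si](C)(C)C)cc1O[Si](C)(C)C)Cc1cc(C(C)(C)C=C)c(O[Si](C)(C)C(C)(C)C)cc1OCOC | intermediate
18 | 4-[(2S,3E)-1-ArA-pent-3-en-2-yl]-6-(2-methylbut-3-en-2-yl)benzene-1,3-diol | C/C=C/[C@@H](c1cc(C(C)(C)C=C)c(O)cc1O)Cc1cc(C(C)(C)C=C)c(O[Si](C)(C)C(C)(C)C)cc1OCOC | intermediate
19 | (2S,3E)-1-ArA-2-ArB-pent-3-ene (bis-TBS ether of 18) | C/C=C/[C@@H](c1cc(C(C)(C)C=C)c(O[Si](C)(C)C(C)(C)C)cc1O[Si](C)(C)C(C)(C)C)Cc1cc(C(C)(C)C=C)c(O[Si](C)(C)C(C)(C)C)cc1OCOC | intermediate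
20 | (4R)-5-ArA-4-ArB-pentane-2,3-diol (2R,3R and 2S,3S syn-diols; C2 and C3 left open in the SMILES) | CC(O)C(O)[C@@H](c1cc(C(C)(C)C=C)c(O[Si](C)(C)C(C)(C)C)cc1O[Si](C)(C)C(C)(C)C)Cc1cc(C(C)(C)C=C)c(O[Si](C)(C)C(C)(C)C)cc1OCOC | intermediate
21 | (2R)-3-ArA-2-ArB-propanal | O=C[C@@H](c1cc(C(C)(C)C=C)c(O[Si](C)(C)C(C)(C)C)cc1O[Si](C)(C)C(C)(C)C)Cc1cc(C(C)(C)C=C)c(O[Si](C)(C)C(C)(C)C)cc1OCOC | intermediate
22 | (2R)-3-ArA-2-ArB-propan-1-ol | OC[C@@H](c1cc(C(C)(C)C=C)c(O[Si](C)(C)C(C)(C)C)cc1O[Si](C)(C)C(C)(C)C)Cc1cc(C(C)(C)C=C)c(O[Si](C)(C)C(C)(C)C)cc1OCOC | intermediate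
23 | (2R)-2-ArB-3-[4-(tert-butyldimethylsilyloxy)-2-hydroxy-5-(2-methylbut-3-en-2-yl)phenyl]propan-1-ol | OC[C@@H](c1cc(C(C)(C)C=C)c(O[Si](C)(C)C(C)(C)C)cc1O[Si](C)(C)C(C)(C)C)Cc1cc(C(C)(C)C=C)c(O[Si](C)(C)C(C)(C)C)cc1O | intermediate
24 | (3R)-3-ArB-7-(tert-butyldimethylsilyloxy)-6-(2-methylbut-3-en-2-yl)-3,4-dihydro-2H-chromene | C=CC(C)(C)c1cc2c(cc1O[Si](C)(C)C(C)(C)C)OC[C@@H](c1cc(C(C)(C)C=C)c(O[Si](C)(C)C(C)(C)C)cc1O[Si](C)(C)C(C)(C)C)C2 | intermediate
25 | Manuifolin E, (3R) | C=CC(C)(C)c1cc2c(cc1O)OC[C@@H](c1cc(C(C)(C)C=C)c(O)cc1O)C2 | target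

## Step count and risks

Total step count: 18. Longest linear sequence: 17 steps (steps 1–8 and 10–18, from 2,4-dihydroxybenzaldehyde); step 9 is the one-step side branch.

Steps most likely to fail:

1. Step 11. Either allyl group may migrate to C3' between the two oxygens, the two shifts running side by side may give a tangled mixture, or chirality transfer may erode through boat or ion-pair pathways.
 Fallback, setting out from 7 (with 12 as partner) and coming back at 19: the tandem mode is given up, the ring B reverse-prenyl group is brought in ready-made, and only the chirality-relaying shift remains, now beside a bulky silyl ether that shields C3'. Aldehyde 7 would be decarbonylated with RhCl(PPh3)3 in refluxing xylene (the vinyl group has no allylic hydrogen and cannot isomerise) to tert-butyl[5-(methoxymethoxy)-2-(2-methylbut-3-en-2-yl)phenoxy]dimethylsilane F1. Its acetal would be cleaved with ZnBr2 and n-PrSH to 3-(tert-butyldimethylsilyloxy)-4-(2-methylbut-3-en-2-yl)phenol F2. Mitsunobu coupling of F2 with alcohol 12 (PPh3, DIAD, inversion) would give 4-{[(2R,3E)-5-ArA-pent-3-en-2-yl]oxy}-2-(tert-butyldimethylsilyloxy)-1-(2-methylbut-3-en-2-yl)benzene F3. Heating F3 with BSA in PhNEt2 should give the trimethylsilyl ether of the rearranged phenol F4 (not isolated) and, after citric acid work-up, 2-[(2S,3E)-1-ArA-pent-3-en-2-yl]-5-(tert-butyldimethylsilyloxy)-4-(2-methylbut-3-en-2-yl)phenol F5. Silylation of F5 (TBSCl, imidazole) gives 19.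

2. Step 7 (with the bromide made in step 6). The electron-rich benzylic bromide may ionise and alkylate itself before it meets the copper acetylide, and base may isomerise the benzylic alkyne to an allene.
 Fallback, setting out from 7 and coming back at 12, with no benzylic halide: aldehyde 7 would be methylenated to an epoxide with trimethylsulfonium iodide and n-BuLi in THF (Corey–Chaykovsky reaction), giving racemic 2-ArA-oxirane F6. F6 would be isomerised with InCl3 (cat.) in THF (Meinwald rearrangement) to 2-ArA-acetaldehyde F7. A Wittig reaction of F7 with 1-(triphenylphosphoranylidene)propan-2-one in CH2Cl2 should give (3E)-5-ArA-pent-3-en-2-one F8. Corey–Bakshi–Shibata reduction of F8 with (R)-1-methyl-3,3-diphenyl-tetrahydro-1H,3H-pyrrolo[1,2-c][1,3,2]oxazaborole (cat.) and catecholborane in toluene at −78 °C (a borane that leaves the vinyl groups alone) should give the S alcohol 12.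

3. Step 13. Osmylation of one of the vinyl groups may compete with that of the propenyl group, giving over-oxidised material.
 Fallback, setting out from 19 and coming back at 21: the alkenes would be told apart by electrophilic oxygen transfer, which favours the disubstituted alkene more strongly. mCPBA with NaHCO3 in CH2Cl2 at 0 °C should give trans-2-methyl-3-[(1R)-2-ArA-1-ArB-ethyl]oxirane F9 (both epoxide diastereomers). Periodic acid (H5IO6) in THF–H2O at 0 °C would then open and cleave F9 to aldehyde 21.

## Further compounds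

F1 | step 11 | tert-butyl[5-(methoxymethoxy)-2-(2-methylbut-3-en-2-yl)phenoxy]dimethylsilane | C=CC(C)(C)c1ccc(OCOC)cc1O[Si](C)(C)C(C)(C)C
F2 | step 11 | 3-(tert-butyldimethylsilyloxy)-4-(2-methylbut-3-en-2-yl)phenol | C=CC(C)(C)c1ccc(O)cc1O[Si](C)(C)C(C)(C)C
F3 | step 11 | 4-{[(2R,3E)-5-ArA-pent-3-en-2-yl]oxy}-2-(tert-butyldimethylsilyloxy)-1-(2-methylbut-3-en-2-yl)benzene | C[C@@H](Oc1ccc(C(C)(C)C=C)c(O[Si](C)(C)C(C)(C)C)c1)/C=C/Cc1cc(C(C)(C)C=C)c(O[Si](C)(C)C(C)(C)C)cc1OCOC
F4 | step 11 | trimethylsilyl ether of F5 | C/C=C/[C@@H](c1cc(C(C)(C)C=C)c(O[Si](C)(C)C(C)(C)C)cc1O[Si](C)(C)C)Cc1cc(C(C)(C)C=C)c(O[Si](C)(C)C(C)(C)C)cc1OCOC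
F5 | step 11 | 2-[(2S,3E)-1-ArA-pent-3-en-2-yl]-5-(tert-butyldimethylsilyloxy)-4-(2-methylbut-3-en-2-yl)phenol | C/C=C/[C@@H](c1cc(C(C)(C)C=C)c(O[Si](C)(C)C(C)(C)C)cc1O)Cc1cc(C(C)(C)C=C)c(O[Si](C)(C)C(C)(C)C)cc1OCOC
F6 | step 7 | 2-ArA-oxirane (racemic) | C1OC1c1cc(C(C)(C)C=C)c(O[Si](C)(C)C(C)(C)C)cc1OCOC
F7 | step 7 | 2-ArA-acetaldehyde | O=CCc1cc(C(C)(C)C=C)c(O[Si](C)(C)C(C)(C)C)cc1OCOC
F8 | step 7 | (3E)-5-ArA-pent-3-en-2-one | CC(=O)/C=C/Cc1cc(C(C)(C)C=C)c(O[Si](C)(C)C(C)(C)C)cc1OCOC
F9 | step 13 | trans-2-methyl-3-[(1R)-2-ArA-1-ArB-ethyl]oxirane (both epoxide diastereomers; epoxide carbons left open in the SMILES) | CC1OC1[C@@H](c1cc(C(C)(C)C=C)c(O[Si](C)(C)C(C)(C)C)cc1O[Si](C)(C)C(C)(C)C)Cc1cc(C(C)(C)C=C)c(O[Si](C)(C)C(C)(C)C)cc1OCOC
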